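Readings and results are calculated for substances that don't exist.

- I started from a small charge: oak held 0.50 M of starting material, and cedar held twice that. Here are the flasks, the earlier runs and the questions.

| flask | starting material | remark | time |
|---|---|---|---|
| oak | 0.50 M | run made earlier |  |
| larch | 0.70 M | run made earlier |  |
| cedar | 1.1 M | run made earlier |  |
| violet | 0.50 M | everything together in a closed stirred flask, run for 6.0 min | 6.0 min |
| amber | 0.50 M | one stirred flow tank at steady state, fed with the mixture as stated, mean residence time 30.0 min |  |
| grey | 0.50 M | one stirred flow tank at steady state, fed with the mixture as stated, mean residence time 6.0 min |  |

- oak (time / min: target / %): 1.33: 0.8; 2.50: 3.7; 4.00: 7.1; 5.00: 11.0; 6.00: 15.3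
- larch (time / min: target / %): 0.417: 0; 0.667: 0; 1.33: 1.6; 2.50: 3.7; 5.00: 11.4
- cedar (time / min: target / %): 1.00: 0.6; 2.00: 2.2; 3.00: 4.9; 4.00: 6.4; 5.00: 10.9

(scatter of a reading: 0.5 percentage points)

- the stated concentrations are those of everything mixed, before any reaction; amounts are the same in each set-up
- the earlier runs were made in a closed, stirred flask

- the set-up with the highest amount of target at the outlet or at the end, in percent of the starting material put in ("none" if the first two lie within 2 percentage points) (violet / amber / grey / none)
- amount of target at the outlet or at the end, in percent of the starting material put in, violet
- amount of target at the outlet or at the end, in percent of the starting material put in, amber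
- amount of target at the outlet or at the end, in percent of the starting material put in, grey

- From oak's last reading I took the chain time: the reading's time divided by the square root of 2 times the target's fraction of the charge. In a chain of two equal first-order steps this estimates the mean time of one step, by the early-time law that the target's fraction is the squared ratio of time to that mean time, divided by 2, and oak gave 10.8 min.
- Cedar's last reading gave 10.7 min, so I treated the steps as first order, and the chain time as a reading with scatter.
- Violet repeated oak's charge and time, so I expected the fraction 15.3%.
- For a tank with equal steps, I took the residence time over the chain time (a Damköhler number) and squared that number over one plus itself.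
- Amber's number was 2.77, which gave my 53.9%. Grey's residence time equals violet's time, so I expected it near violet.
- I then turned the question round. For amber to sink to the fraction I expected for violet, with that fraction held fixed, the chain time would have had to be 46.7 min, which is 4.32 times the reading.
- The forecast named amber, with 15% for violet, 58% for amber and 16% for grey. Its amber is above my 53.9%, and it warned that “the individual constants are poorly fixed”.

- Amber gave 49.7% and violet 14.8%, so amber came out best, and the forecast's amber stood 8.3 percentage points higher.

    intermediate A → intermediate B (k = 0.00454 s⁻¹)
    starting material ⇌ dormant form (K = 0.480, k = 3.52 × 10⁻⁴ s⁻¹)
    intermediate B → target (k = 0.0498 s⁻¹)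
    starting material → intermediate A (k = 0.00112 s⁻¹)
    2 starting material → homo dimer (k = 5.68 × 10⁻⁴ M⁻¹ s⁻¹)

- The two early steps were unequal: the half-life of starting material by its conversion into intermediate A alone was 10 min, longer than the 2.5 min of intermediate A by its conversion into intermediate B alone. Grey's Damköhler number, by the same chain time, was 0.553, which reckons to 12.7%, and grey stood at 14.5%.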